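**Retrosynthetic overview** (TBS = tert-butyldimethylsilyl)
1. Target 23 ⇒ (global desilylation, Mitsunobu esterification with p-coumaric acid) oxepine alcohol 20, whose acid is carried as a TBS ester.
2. 20 ⇒ achiral furan diol 17. O1–C2 of the oxepine is cut in the retro-oxa-Michael sense to a Z-aroylacrylic silyl ester. That ester is the singlet-oxygen product of a 2-silyl-5-aryl-3-alkylfuran. Both events run in one flask, the second under a chiral squaramide.
3. Enabling feature: aryl C=O / CH2 / oxepine C2 / CO2H form a 1,4-dioxygenated four-carbon unit, which matches the four carbons of a furan ring. Ring oxygen O1 sits β to the aryl ketone. The endocyclic C5=C6 double bond (Z in the open chain) holds C7–OH next to C2.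
4. 17 ⇒ B-alkyl Suzuki–Miyaura union of vinylfuran 15 with Z-iodo diol 7. 15 comes from furan-3-carbaldehyde by C2 silylation, C5 Negishi arylation and Wittig. 7 comes from carbomagnesiation of propargyl alcohol and Riley oxidation.
5. Ring order: both benzene rings and the furan are bought. The oxepine is the only ring made (step 8), and the furan ring is consumed in making it.

Key step: step 8

Assumption: precedent does not fix the sense of induction of a cinchona squaramide on this new substrate class. The quinidine-derived catalyst is written; its quinine-derived pseudo-enantiomer would be used if the first run shows the opposite sense.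

**Step 1**
Reactants: 1 5-bromo-2-methylpent-2-ene; 2 prop-2-yn-1-ol
Product: 6 (2Z)-3-iodo-2-(4-methylpent-3-en-1-yl)prop-2-en-1-ol, via homoprenylmagnesium bromide 3 (not isolated), via chloromagnesium propargyl alkoxide 4 (not isolated), via oxamagnesole 5 (not isolated)
Conditions: 1, Mg, THF, 40 °C; separately 2, i-PrMgCl (1.0 equiv), THF, −20 °C; CuI (10 mol %), then 3 (1.5 equiv), −20 °C → rt; I2, THF, −40 → 0 °C; aq NH4Cl/Na2S2O3
Reagents that add atoms: iodine, II
Why: Copper-catalysed, alkoxide-directed anti-carbomagnesiation puts the alkyl group on the internal alkyne carbon and magnesium on the terminal carbon inside a five-membered oxamagnesacycle, so iodinolysis with retention fixes iodine cis to CH2OH, which is the Z geometry of the later ring alkene.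

**Step 2**
Reactants: 6 (2Z)-3-iodo-2-(4-methylpent-3-en-1-yl)prop-2-en-1-ol
Product: 7 (2E,6Z)-6-(hydroxymethyl)-7-iodo-2-methylhepta-2,6-dien-1-ol
Conditions: SeO2 (0.3 equiv), t-BuOOH (2.5 equiv, decane), salicylic acid (0.1 equiv), CH2Cl2, 0 °C → rt
Reagents that add atoms: tert-butyl hydroperoxide, CC(C)(C)OO
Why: Riley allylic oxidation (ene reaction, then [2,3]-sigmatropic shift) should take the electron-rich gem-dimethyl alkene at its E methyl group, as in geranyl derivatives, while the iodoalkene is deactivated.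

**Step 3**
Reactants: 8 furan-3-carbaldehyde
Product: 10 2-(tert-butyldimethylsilyl)furan-3-carbaldehyde, via dilithiated amino alkoxide 9 (not isolated)
Conditions: Me2NCH2CH2NHMe, n-BuLi, THF, −78 °C; 8, −78 → −20 °C; n-BuLi (1.2 equiv), −20 °C; TBSCl, −78 °C → rt; aq NH4Cl
Reagents that add atoms: tert-butyldimethylsilyl chloride, CC(C)(C)[Si](C)(C)Cl
Why: In situ protection of the aldehyde as a chelating lithium α-amino alkoxide directs ortho-lithiation to the neighbouring α-position C2, and silylation followed by aqueous work-up returns the aldehyde.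

**Step 4**
Reactants: 11 2-bromobenzene-1,4-diol
Product: 12 2-bromo-1,4-bis(tert-butyldimethylsilyloxy)benzene
Conditions: TBSCl (2.3 equiv), imidazole, DMF, rt
Reagents that add atoms: tert-butyldimethylsilyl chloride, CC(C)(C)[Si](C)(C)Cl
Why: Standard imidazole-promoted silylation caps both phenols with the group that also serves at the furan and is removed last.

**Step 5**
Reactants: 10 2-(tert-butyldimethylsilyl)furan-3-carbaldehyde; 12 2-bromo-1,4-bis(tert-butyldimethylsilyloxy)benzene
Product: 14 5-[2,5-bis(tert-butyldimethylsilyloxy)phenyl]-2-(tert-butyldimethylsilyl)furan-3-carbaldehyde, via zincated amino alkoxide 13 (not isolated)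
Conditions: morpholine, n-BuLi, THF, −78 °C; 10; s-BuLi (1.1 equiv), −78 °C; ZnCl2 (1.2 equiv), −78 °C → rt; 12, Pd(OAc)2 (2 mol %), SPhos (4 mol %), 40 °C; aq NH4Cl
Reagents that add atoms: none
Why: With C2 blocked by silicon and the aldehyde masked as a non-chelating morpholine α-amino alkoxide, C5–H is the only acidic α-position, so lithiation, zincation and Negishi coupling join furan C5 to the aryl bromide without exposing the aryl silyl ethers to organolithiums.

**Step 6**
Reactants: 14 5-[2,5-bis(tert-butyldimethylsilyloxy)phenyl]-2-(tert-butyldimethylsilyl)furan-3-carbaldehyde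
Product: 15 5-[2,5-bis(tert-butyldimethylsilyloxy)phenyl]-2-(tert-butyldimethylsilyl)-3-vinylfuran
Conditions: Ph3PCH3Br, KHMDS, THF, 0 °C; then 14, 0 °C → rt
Reagents that add atoms: methyltriphenylphosphonium bromide, C[P+](c1ccccc1)(c1ccccc1)c1ccccc1.[Br-]
Why: Wittig methylenation of an aromatic aldehyde with the preformed ylide leaves no free base that could attack the aryl silyl ethers.

**Step 7**
Reactants: 15 5-[2,5-bis(tert-butyldimethylsilyloxy)phenyl]-2-(tert-butyldimethylsilyl)-3-vinylfuran; 7 (2E,6Z)-6-(hydroxymethyl)-7-iodo-2-methylhepta-2,6-dien-1-ol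
Product: 17 5-[2,5-bis(tert-butyldimethylsilyloxy)phenyl]-2-(tert-butyldimethylsilyl)-3-[(3Z,7E)-9-hydroxy-4-(hydroxymethyl)-8-methylnona-3,7-dien-1-yl]furan, via furylethyl-9-BBN 16 (not isolated)
Conditions: 9-BBN (1.2 equiv), THF, rt; then 7, Pd(dppf)Cl2 (5 mol %), aq K3PO4 (3 M), THF/DMF, rt
Reagents that add atoms: none
Why: 9-BBN adds anti-Markovnikov to the only alkene of 15, and the B-alkyl Suzuki–Miyaura coupling with the alkenyl iodide proceeds with retention of the Z geometry and tolerates the two free hydroxyl groups.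

**Step 8**
Reactants: 17 5-[2,5-bis(tert-butyldimethylsilyloxy)phenyl]-2-(tert-butyldimethylsilyl)-3-[(3Z,7E)-9-hydroxy-4-(hydroxymethyl)-8-methylnona-3,7-dien-1-yl]furan
Product: 20 tert-butyldimethylsilyl (2R)-2-{2-[2,5-bis(tert-butyldimethylsilyloxy)phenyl]-2-oxoethyl}-6-[(3E)-5-hydroxy-4-methylpent-3-en-1-yl]-2,3,4,7-tetrahydrooxepine-2-carboxylate, via endoperoxide 18 (not isolated), via Z-keto silyl ester 19 (not isolated)
Conditions: O2, tetraphenylporphyrin (1 mol %), white LED, toluene/CH2Cl2 (4:1), −78 °C; Ar purge, −78 → −30 °C; then quinidine-derived squaramide 3-{[3,5-bis(trifluoromethyl)phenyl]amino}-4-{[(9R)-6'-methoxycinchonan-9-yl]amino}cyclobut-3-ene-1,2-dione (10 mol %), 4 Å MS, −30 °C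
Reagents that add atoms: oxygen, O=O
Why: Proposed new method: singlet oxygen adds [4+2] across C2 and C5 of the electron-rich trisubstituted furan to give 18, whose silyl group shifts on warming from carbon to the adjacent peroxide oxygen with O–O cleavage and ring opening, which unmasks the aryl ketone, the Z-alkene and the carboxyl group (already as its TBS ester) in 19; the squaramide NH pair then binds the aryl ketone while the quinuclidine nitrogen takes up the proton of the allylic CH2OH, the oxygen adds to the β-carbon and the enol is protonated to the CH2 group. The closest known reaction types are the regiospecific photooxygenation of 2-silylfurans to Z-4-oxo-2-enoic silyl esters and the aminothiourea- or squaramide-catalysed oxy-Michael cycloetherification of hydroxy aryl enones to five- and six-membered ethers; what is new is their union in one flask, the seven-membered ring and the fully substituted carbon. The furan ring is opened and the oxepine ring closes in the 7-exo-trig mode. The only new stereocenter, C2, is set by the catalyst, which presents one face of the planar enone to the bound hydroxyl group, since nothing in the achiral substrate biases it. The step needs oxygen to take the furan and not the two trisubstituted alkenes (a silyl-, aryl- and alkyl-substituted furan should react far faster at −78 °C than alkenes that carry an allylic oxygen), silicon at C2 decides which α-carbon becomes the carboxyl group, the ketone outweighs the ester so that attack goes to the carbon β to the ketone, and only the hydroxyl group held cis by the Z-alkene can reach that carbon (the other one would need an eleven-membered ring). The cis relation of aroyl and ester groups inherited from the furan raises the energy of 19 above that of its E isomer and so adds driving force to a closure that might otherwise be near thermoneutral, and the absence of added base or salt leaves the catalyst as the only promoter.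

**Step 9**
Reactants: 20 oxepine TBS ester alcohol; 21 (E)-3-(4-hydroxyphenyl)prop-2-enoic acid (p-coumaric acid)
Product: 22 tert-butyldimethylsilyl (2R)-2-{2-[2,5-bis(tert-butyldimethylsilyloxy)phenyl]-2-oxoethyl}-6-[(3E)-5-{[(2E)-3-(4-hydroxyphenyl)prop-2-enoyl]oxy}-4-methylpent-3-en-1-yl]-2,3,4,7-tetrahydrooxepine-2-carboxylate
Conditions: 21 (1.5 equiv), PPh3, DIAD (1.3 equiv each), THF, 0 °C → rt
Reagents that add atoms: none
Why: The Mitsunobu esterification is neutral, activates the only free (primary allylic) alcohol and takes the carboxyl group of 21 in preference to its far less acidic phenol, so neither the silyl ester nor the β-alkoxy ketone is disturbed.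

**Step 10**
Reactants: 22 coumarate with two aryl TBS ethers and one TBS ester
Product: 23 (2R)-2-[2-(2,5-dihydroxyphenyl)-2-oxoethyl]-6-[(3E)-5-{[(2E)-3-(4-hydroxyphenyl)prop-2-enoyl]oxy}-4-methylpent-3-en-1-yl]-2,3,4,7-tetrahydrooxepine-2-carboxylic acid (target)
Conditions: Et3N·3HF (excess), THF/MeCN, 0 °C → rt, Ar
Reagents that add atoms: none
Why: Mildly acidic fluoride cleaves both aryl silyl ethers and the silyl ester in one operation without any base, so retro-oxa-Michael opening, chromanone formation through the freed ortho-phenol, ester cleavage and hydroquinone oxidation should all be avoided and C2 stays intact.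

**Compound list**
1 | 5-bromo-2-methylpent-2-ene | CC(C)=CCCBr | starting material
2 | prop-2-yn-1-ol | C#CCO | starting material
3 | (4-methylpent-3-en-1-yl)magnesium bromide | CC(C)=CCC[Mg]Br | intermediate
4 | chloromagnesium prop-2-yn-1-olate | C#CCO[Mg]Cl | intermediate
5 | 4-(4-methylpent-3-en-1-yl)-2,5-dihydro-1,2-oxamagnesole | CC(C)=CCCC1=C[Mg]OC1 | intermediate
6 | (2Z)-3-iodo-2-(4-methylpent-3-en-1-yl)prop-2-en-1-ol | OC/C(CCC=C(C)C)=C\I | intermediate
7 | (2E,6Z)-6-(hydroxymethyl)-7-iodo-2-methylhepta-2,6-dien-1-ol | OC/C(CC/C=C(\C)CO)=C\I | intermediate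
8 | furan-3-carbaldehyde | O=Cc1ccoc1 | starting material
9 | C2-lithiated lithium α-amino alkoxide of 8 (trimethylethylenediamine adduct) | [Li]OC(c1ccoc1[Li])N(C)CCN(C)C | intermediate
10 | 2-(tert-butyldimethylsilyl)furan-3-carbaldehyde | O=Cc1ccoc1[Si](C)(C)C(C)(C)C | intermediate
11 | 2-bromobenzene-1,4-diol | Oc1ccc(O)c(Br)c1 | starting material
12 | 2-bromo-1,4-bis(tert-butyldimethylsilyloxy)benzene | CC(C)(C)[Si](C)(C)Oc1ccc(O[Si](C)(C)C(C)(C)C)c(Br)c1 | intermediate
13 | C5-chlorozincated lithium α-amino alkoxide of 10 (morpholine adduct) | [Li]OC(N1CCOCC1)c1cc([Zn]Cl)oc1[Si](C)(C)C(C)(C)C | intermediate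
14 | 5-[2,5-bis(tert-butyldimethylsilyloxy)phenyl]-2-(tert-butyldimethylsilyl)furan-3-carbaldehyde | O=Cc1cc(oc1[Si](C)(C)C(C)(C)C)-c1cc(O[Si](C)(C)C(C)(C)C)ccc1O[Si](C)(C)C(C)(C)C | intermediate
15 | 5-[2,5-bis(tert-butyldimethylsilyloxy)phenyl]-2-(tert-butyldimethylsilyl)-3-vinylfuran | C=Cc1cc(oc1[Si](C)(C)C(C)(C)C)-c1cc(O[Si](C)(C)C(C)(C)C)ccc1O[Si](C)(C)C(C)(C)C | intermediate
16 | 9-{2-[5-aryl-2-(tert-butyldimethylsilyl)furan-3-yl]ethyl}-9-borabicyclo[3.3.1]nonane | C1CC2CCCC(C1)B2CCc1cc(oc1[Si](C)(C)C(C)(C)C)-c1cc(O[Si](C)(C)C(C)(C)C)ccc1O[Si](C)(C)C(C)(C)C | intermediate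
17 | 5-[2,5-bis(tert-butyldimethylsilyloxy)phenyl]-2-(tert-butyldimethylsilyl)-3-[(3Z,7E)-9-hydroxy-4-(hydroxymethyl)-8-methylnona-3,7-dien-1-yl]furan | OC/C(CC/C=C(\C)CO)=C\CCc1cc(oc1[Si](C)(C)C(C)(C)C)-c1cc(O[Si](C)(C)C(C)(C)C)ccc1O[Si](C)(C)C(C)(C)C | intermediate
18 | 1-aryl-4-(tert-butyldimethylsilyl)-5-alkyl-2,3,7-trioxabicyclo[2.2.1]hept-5-ene (furan endoperoxide, racemic) | CC(C)(C)[Si](C)(C)C12OOC(O1)(C=C2CC/C=C(\CO)CC/C=C(\C)CO)c1cc(O[Si](C)(C)C(C)(C)C)ccc1O[Si](C)(C)C(C)(C)C | intermediate
19 | tert-butyldimethylsilyl (2Z)-4-[2,5-bis(tert-butyldimethylsilyloxy)phenyl]-2-[(3Z,7E)-9-hydroxy-4-(hydroxymethyl)-8-methylnona-3,7-dien-1-yl]-4-oxobut-2-enoate | CC(C)(C)[Si](C)(C)OC(=O)/C(CC/C=C(\CO)CC/C=C(\C)CO)=C\C(=O)c1cc(O[Si](C)(C)C(C)(C)C)ccc1O[Si](C)(C)C(C)(C)C | intermediate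
20 | tert-butyldimethylsilyl (2R)-2-{2-[2,5-bis(tert-butyldimethylsilyloxy)phenyl]-2-oxoethyl}-6-[(3E)-5-hydroxy-4-methylpent-3-en-1-yl]-2,3,4,7-tetrahydrooxepine-2-carboxylate | C/C(=C\CCC1=CCC[C@@](CC(=O)c2cc(O[Si](C)(C)C(C)(C)C)ccc2O[Si](C)(C)C(C)(C)C)(C(=O)O[Si](C)(C)C(C)(C)C)OC1)CO | intermediate
21 | (E)-3-(4-hydroxyphenyl)prop-2-enoic acid | OC(=O)/C=C/c1ccc(O)cc1 | starting material
22 | p-coumarate of 20 | C/C(=C\CCC1=CCC[C@@](CC(=O)c2cc(O[Si](C)(C)C(C)(C)C)ccc2O[Si](C)(C)C(C)(C)C)(C(=O)O[Si](C)(C)C(C)(C)C)OC1)COC(=O)/C=C/c1ccc(O)cc1 | intermediate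
23 | CNP0602535.1 | C/C(=C\CCC1=CCC[C@@](CC(=O)c2cc(O)ccc2O)(C(=O)O)OC1)COC(=O)/C=C/c1ccc(O)cc1 | target

**Step count and linear sequence**
- Total step count: 10.
- Longest linear sequence: 7 steps (8 → 10 → 14 → 15 → 17 → 20 → 22 → 23, that is steps 3, 5, 6, 7, 8, 9 and 10).

**Steps most likely to fail**

Step 8. The seven-membered closure may stall or run with poor facial selectivity. The silyl group may move from the ester oxygen to give the cyclic pseudo-ester. The amine may shift the double bond out of conjugation with the ketone and so open the way to a six-membered closure. The fallback uses known chemistry, sets out from 17 and comes back at 20.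
- 17 is photooxygenated as before, but the cold solution is quenched with water. This hydrolyses the silyl ester and gives the γ-hydroxybutenolide F1, the ring tautomer of the Z-keto acid.
- Et3N in dry CH2Cl2 closes the oxepine by ordinary base-mediated oxa-Michael addition to the racemic oxepine acid F2.
- Crystallisation with 1-phenylethylamine gives the ammonium salt of the R acid F3. The amine is taken as the enantiomer that forms the less soluble salt with the R acid.
- The acid from the mother liquor is re-equilibrated with Et3N through the reversible addition and returned to the resolution.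
- Acidification frees the R acid F4. One equivalent of TBSCl with Et3N at 0 °C silylates the carboxylate ahead of the primary alcohol and gives 20.

Step 5. The α-amino alkoxide may collapse during the warm coupling stage, the furylzinc may be protonated, or oxidative addition into the hindered, electron-rich bromide may be too slow. The fallback sets out from 12 and comes back at 14.
- Suzuki–Miyaura coupling of 12 with commercial 4-formylfuran-2-boronic acid (Pd(OAc)2, SPhos, K3PO4, THF/H2O, 40 °C) gives 5-[2,5-bis(tert-butyldimethylsilyloxy)phenyl]furan-3-carbaldehyde F5.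
- The directed C2 lithiation and silylation of step 3 is then run on F5, where C2–H is the only α-hydrogen left, to give 14.
- Step 3 on 8 drops out.

Step 9. The silyl ester may be lost on handling of 20, it may exchange with the free carboxylic acid of 21, or the phenol may be alkylated. The fallback changes from alcohol activation to acyl transfer with a proton-free donor. It sets out from 20 and 21 and comes back at 23.
- 21 is bis-silylated (TBSCl, imidazole, DMF) to the silyl ester silyl ether F6.
- Brief treatment with K2CO3 in aqueous MeOH/THF cleaves only the silyl ester to give (E)-3-[4-(tert-butyldimethylsilyloxy)phenyl]prop-2-enoic acid F7.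
- Oxalyl chloride with catalytic DMF gives the acid chloride F8.
- 20 is acylated with F8 in pyridine/CH2Cl2 at 0 °C to the tetrasilyl compound F9.
- F9 gives 23 under the conditions of step 10.

**Further compounds**
F1 | step 8 | 5-[2,5-bis(tert-butyldimethylsilyloxy)phenyl]-5-hydroxy-3-[(3Z,7E)-9-hydroxy-4-(hydroxymethyl)-8-methylnona-3,7-dien-1-yl]furan-2(5H)-one (racemic) | O=C1OC(O)(C=C1CC/C=C(\CO)CC/C=C(\C)CO)c1cc(O[Si](C)(C)C(C)(C)C)ccc1O[Si](C)(C)C(C)(C)C
F2 | step 8 | racemic 2-{2-[2,5-bis(tert-butyldimethylsilyloxy)phenyl]-2-oxoethyl}-6-[(3E)-5-hydroxy-4-methylpent-3-en-1-yl]-2,3,4,7-tetrahydrooxepine-2-carboxylic acid | C/C(=C\CCC1=CCCC(CC(=O)c2cc(O[Si](C)(C)C(C)(C)C)ccc2O[Si](C)(C)C(C)(C)C)(C(=O)O)OC1)CO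
F3 | step 8 | 1-phenylethylamine salt of the R acid (the amine, a single enantiomer, is written without its stereodescriptor) | C/C(=C\CCC1=CCC[C@@](CC(=O)c2cc(O[Si](C)(C)C(C)(C)C)ccc2O[Si](C)(C)C(C)(C)C)(C(=O)O)OC1)CO.CC(N)c1ccccc1
F4 | step 8 | (2R)-2-{2-[2,5-bis(tert-butyldimethylsilyloxy)phenyl]-2-oxoethyl}-6-[(3E)-5-hydroxy-4-methylpent-3-en-1-yl]-2,3,4,7-tetrahydrooxepine-2-carboxylic acid | C/C(=C\CCC1=CCC[C@@](CC(=O)c2cc(O[Si](C)(C)C(C)(C)C)ccc2O[Si](C)(C)C(C)(C)C)(C(=O)O)OC1)CO
F5 | step 5 | 5-[2,5-bis(tert-butyldimethylsilyloxy)phenyl]furan-3-carbaldehyde | O=Cc1coc(c1)-c1cc(O[Si](C)(C)C(C)(C)C)ccc1O[Si](C)(C)C(C)(C)C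
F6 | step 9 | tert-butyldimethylsilyl (E)-3-[4-(tert-butyldimethylsilyloxy)phenyl]prop-2-enoate | CC(C)(C)[Si](C)(C)OC(=O)/C=C/c1ccc(O[Si](C)(C)C(C)(C)C)cc1
F7 | step 9 | (E)-3-[4-(tert-butyldimethylsilyloxy)phenyl]prop-2-enoic acid | OC(=O)/C=C/c1ccc(O[Si](C)(C)C(C)(C)C)cc1
F8 | step 9 | (E)-3-[4-(tert-butyldimethylsilyloxy)phenyl]prop-2-enoyl chloride | ClC(=O)/C=C/c1ccc(O[Si](C)(C)C(C)(C)C)cc1
F9 | step 9 | O-TBS-p-coumarate of 20 | C/C(=C\CCC1=CCC[C@@](CC(=O)c2cc(O[Si](C)(C)C(C)(C)C)ccc2O[Si](C)(C)C(C)(C)C)(C(=O)O[Si](C)(C)C(C)(C)C)OC1)COC(=O)/C=C/c1ccc(O[Si](C)(C)C(C)(C)C)cc1
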